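The synthesis rests on leaving out the benzo ring of the catechol-bearing flavanone, unit B. That ring (C4a–C8a, oxygens on C5 and C7) is achiral and can be supplied by an acetoacetate equivalent. The two neighbouring stereocentres, C2 (catechol ring, O1) and C3 (joined to C8' of unit A), both lie in the oxygen heterocycle. One hetero-Diels–Alder reaction, catalysed by Ti(OiPr)4/(R)-BINOL, joins 3,4-bis(benzyloxy)benzaldehyde to a 4-aryl-1-methoxy-3-silyloxybutadiene. It forms C2–C3 and O1–C8a, closes the heterocycle as a dihydropyranone and fixes C2. C3 then follows by equilibration. The congested C3–C8' link enters with the diene. The diene's aryl ring carries a MOM ether on O1' and a bromine on C4a'.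

Key step: step 10

Numbering: unit B (catechol flavanone) is unprimed (O1, C2 to C8a) and unit A (4-hydroxyphenyl flavanone) is primed. These labels are used from the first intermediate on. Ar = 4,6-bis(benzyloxy)-3-bromo-2-(methoxymethoxy)phenyl, Ar' = 3,4-bis(benzyloxy)phenyl, Bn = benzyl.

Assumption: Ti(OiPr)4/(R)-BINOL is taken to open the Re face of an aromatic aldehyde (as in its allylations and aldol reactions), and (S)-t-BuPyOX to give the (2'R) adduct (as with cyclic enones). If either sense proves reversed, the ligand antipode is used.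

Remark: O1 of a dihydropyranone is a vinylogous carboxylate, so a C3 enolate can in principle break C2–O1 from step 10 onward. Most later steps are therefore neutral or acidic, or use only as much base as the phenols bind; the one exception is the mildly basic first stage of step 17.

Step 1
Reactants: 1 2,4,6-trihydroxybenzaldehyde
Product: 2 2,4-bis(benzyloxy)-6-hydroxybenzaldehyde
Conditions: BnBr (2.05 equiv), K2CO3, DMF, 0 °C → rt
Reagents that add atoms: benzyl bromide, BrCc1ccccc1
Why: Williamson etherification: the para hydroxyl and one ortho hydroxyl are alkylated, while the last ortho hydroxyl stays locked in a hydrogen bond to the formyl group, which singles out the oxygen that becomes O1'.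

Step 2
Reactants: 2 2,4-bis(benzyloxy)-6-hydroxybenzaldehyde
Product: 3 4,6-bis(benzyloxy)-3-bromo-2-hydroxybenzaldehyde
Conditions: NBS (1.0 equiv), i-Pr2NH (10 mol %), CH2Cl2, −10 °C
Reagents that add atoms: N-bromosuccinimide, O=C1CCC(=O)N1Br
Why: Electrophilic aromatic bromination (amine-mediated ortho-bromination of a phenol): the free hydroxyl directs to its ortho carbon, which is also less crowded than the carbon between two benzyloxy groups, so the handle for the later acetyl group lands on the future C4a' while the molecule is still simple.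

Step 3
Reactants: 3 4,6-bis(benzyloxy)-3-bromo-2-hydroxybenzaldehyde
Product: 4 4,6-bis(benzyloxy)-3-bromo-2-(methoxymethoxy)benzaldehyde (ArCHO)
Conditions: NaH, MOMCl, DMF, 0 °C
Reagents that add atoms: chloromethyl methyl ether, COCCl
Why: O-alkylation of the phenoxide to a formaldehyde acetal; the small MOM group is orthogonal to benzyl and, unlike a free phenol, cannot add to a neighbouring carbonyl group later.

Step 4
Reactants: 4 ArCHO
Product: 5 (±)-2-Ar-oxirane
Conditions: Me3S+ I−, NaH, DMSO–THF, 0 °C → rt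
Reagents that add atoms: trimethylsulfonium iodide, C[S+](C)C.[I-]
Why: Corey–Chaykovsky epoxidation: the unstabilised sulfonium ylide adds irreversibly even to this electron-rich, doubly ortho-substituted aldehyde and needs no acid, so the MOM ether is safe (the racemic centre is erased in step 5).

Step 5
Reactants: 5 (±)-2-Ar-oxirane
Product: 6 2-Ar-acetaldehyde
Conditions: InCl3 (5 mol %), THF, rt; used at once
Reagents that add atoms: none
Why: Meinwald rearrangement: the trialkoxyaryl group makes benzylic C–O ionisation easy with a trace of Lewis acid, and a 1,2-hydride shift delivers the arylacetaldehyde without protic acid.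

Step 6
Reactants: 6 2-Ar-acetaldehyde
Product: 7 (±)-1-Ar-but-3-yn-2-ol
Conditions: HC≡CMgBr, THF, −78 → 0 °C; aq. NH4Cl
Reagents that add atoms: ethynylmagnesium bromide, C#C[Mg]Br
Why: 1,2-Addition of an alkynyl Grignard reagent to the aldehyde at low temperature outruns enolisation, and the aryl bromide does not exchange with an alkynylmagnesium (the racemic carbinol is oxidised next).

Step 7
Reactants: 7 (±)-1-Ar-but-3-yn-2-ol
Product: 8 1-Ar-but-3-yn-2-one
Conditions: Dess–Martin periodinane, CH2Cl2, 0 °C → rt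
Reagents that add atoms: none
Why: Dess–Martin oxidation of the propargylic alcohol under near-neutral conditions that touch neither the electron-rich ring nor the acetal.

Step 8
Reactants: 8 1-Ar-but-3-yn-2-one
Product: 9 (E)-1-Ar-4-methoxybut-3-en-2-one
Conditions: MeOH, DABCO (10 mol %), CH2Cl2, 0 °C
Reagents that add atoms: methanol, CO
Why: Amine-catalysed oxa-Michael addition of methanol to the terminal ynone, which settles on the more stable (E)-β-methoxy enone.

Step 9
Reactants: 9 (E)-1-Ar-4-methoxybut-3-en-2-one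
Product: 10 (1E,3Z)-4-Ar-1-methoxy-3-(trimethylsilyloxy)buta-1,3-diene
Conditions: Me3SiOTf, Et3N, Et2O, 0 °C; pentane, cold NaHCO3 wash; used crude
Reagents that add atoms: trimethylsilyl triflate, C[Si](C)(C)OS(=O)(=O)C(F)(F)F
Why: Soft enolisation and O-silylation: the benzylic CH2 is the only enolisable position, and allylic strain puts the aryl group cis to the siloxy group (3Z), so it points outward in the s-cis diene.

Step 10
Reactants: 10 (1E,3Z)-4-Ar-1-methoxy-3-(trimethylsilyloxy)buta-1,3-diene; 11 3,4-bis(benzyloxy)benzaldehyde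
Product: 14 (2R,3S)-2-Ar'-3-Ar-2,3-dihydro-4H-pyran-4-one (2,3-trans), via aldol silyl ether 12 (not isolated), via cis-pyranone 13 (not isolated)
Conditions: Ti(OiPr)4 (20 mol %), (R)-BINOL (40 mol %), 4 Å MS, CH2Cl2, −20 → 0 °C; CF3CO2H (0.3 equiv), 0 °C; DBU (0.5 equiv), 0 °C → rt
Reagents that add atoms: none
Why: The chiral Lewis acid formed from Ti(OiPr)4 and (R)-BINOL (tetravalent titanium) binds aldehyde 11, and the aryl-bearing diene terminus attacks the carbonyl carbon (C2–C3), either in concert with O–C bonding or as a Mukaiyama aldol giving 12, which CF3CO2H then cyclises. The closest known reaction is the catalytic enantioselective hetero-Diels–Alder reaction of aromatic aldehydes with 1-methoxy-3-silyloxydienes, 4-alkyl congeners included, so only the bulk of the 2,6-dioxygenated aryl group is untested. The one ring closes as a formal [4+2] cycloaddition; in the stepwise variant the C2 oxygen adds 6-endo-trig to the methoxy-bearing carbon (O1–C8a) and the methoxy group is expelled. C2 is set by the ligand, which leaves the Re face of the bound aldehyde open, and C3 is set thermodynamically, DBU enolising C3–H of 13 until both aryl groups are equatorial (2,3-trans). The step needs regiocontrol, which the 1,3-donor pattern supplies by making the aryl-bearing carbon the only nucleophilic terminus, and it needs an accessible s-cis conformer, which the (3Z) geometry secures; the aldehyde cannot enolise. Because the C3 enolate could expel O1, the base is substoichiometric, cold and brief, and enantiomeric purity is checked before going on.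

Step 11
Reactants: 15 2,2,6-trimethyl-4H-1,3-dioxin-4-one
Product: 16 2,2-dimethyl-6-methylidene-4-(trimethylsilyloxy)-6H-1,3-dioxine
Conditions: LiN(iPr)2, THF, −78 °C; Me3SiCl
Reagents that add atoms: chlorotrimethylsilane, C[Si](C)(C)Cl
Why: Kinetic γ-deprotonation of the dioxinone and O-silylation give the cross-conjugated silyl dienol ether, the standard vinylogous acetoacetate nucleophile.

Step 12
Reactants: 14 (2R,3S)-2-Ar'-3-Ar-2,3-dihydro-4H-pyran-4-one; 16 silyl dienol ether
Product: 17 (2R,3S,6S)-2-Ar'-3-Ar-6-[(2,2-dimethyl-4-oxo-4H-1,3-dioxin-6-yl)methyl]-4-(trimethylsilyloxy)-3,6-dihydro-2H-pyran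
Conditions: Me3SiOTf (20 mol %), CH2Cl2, −78 °C; Et3N quench, cold NaHCO3 wash; used crude
Reagents that add atoms: none
Why: Vinylogous Mukaiyama–Michael addition: Me3SiOTf turns the vinylogous ester into a 4-silyloxy oxocarbenium ion, the γ-carbon of 16 attacks it axially at C8a anti to the C2 aryl group, and silyl transfer leaves a regiodefined C4=C4a enol silane (the C8a centre is erased in step 13).

Step 13
Reactants: 17 enol silane
Product: 18 (2R,3S)-2-Ar'-3-Ar-6-[(2,2-dimethyl-4-oxo-4H-1,3-dioxin-6-yl)methyl]-2,3-dihydro-4H-pyran-4-one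
Conditions: Pd(OAc)2 (1.1 equiv), MeCN, rt
Reagents that add atoms: none
Why: Saegusa–Ito oxidation: divalent palladium takes up the enol silane at C4a, and β-hydride elimination of the only available hydrogen (C8a–H) restores C4a=C8a, supplying the oxidation level of the arene without an electrophilic halogen, which the trialkoxyaryl ring would intercept.

Step 14
Reactants: 18 dioxinone-substituted dihydropyranone
Product: 20 (2R,3S)-2-Ar'-3-Ar-5,7-dihydroxychroman-4-one, via acylketene 19 (not isolated)
Conditions: toluene (high dilution, dry), 110 °C, N2 stream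
Reagents that add atoms: none
Why: Proposed new method: retro-[4+2] loss of acetone from the dioxinone (the known way to acylketenes) gives 19, whose C7 ketone enolises towards the doubly activated C8 methylene to a dienylketene (C5=C6–C7=C8–C8a=C4a) that forms C5–C4a by 6π electrocyclisation (equivalently, attack of the dienol carbon C4a on the ketene) and tautomerises to the 5,7-dihydroxy arene under neutral conditions that leave C2 and C3 alone, while the closed oxygen ring holds C4 trans to C8 across C4a=C8a and so excludes the competing aldol mode; the closest known reactions are the dienylketene electrocyclisation that ends cyclobutenone-based benzannulations and thermal dioxinone-to-acylketene cyclisations.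

Step 15
Reactants: 20 (2R,3S)-2-Ar'-3-Ar-5,7-dihydroxychroman-4-one
Product: 21 (2R,3S)-5,7-bis(benzyloxy)-2-Ar'-3-Ar-chroman-4-one
Conditions: KN(SiMe3)2 (2.0 equiv), THF, −78 °C; BnBr, n-Bu4NI, DMF, → rt
Reagents that add atoms: benzyl bromide, BrCc1ccccc1
Why: Williamson etherification with exactly two equivalents of base: all base is stored in the two phenoxides, which are too weak to enolise C3–H, so the chalcone-type ring opening that accompanies benzylation of flavanones with excess carbonate is avoided.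

Step 16
Reactants: 21 (2R,3S)-5,7-bis(benzyloxy)-2-Ar'-3-Ar-chroman-4-one
Product: 23 compound 21 carrying acetyl in place of bromine at C4a', via 1-ethoxyvinyl arene 22 (not isolated)
Conditions: Bu3SnC(OEt)=CH2, Pd(PPh3)4 (10 mol %), toluene, 105 °C; then 1 M HCl, THF, 0 °C
Reagents that add atoms: tributyl(1-ethoxyvinyl)stannane, CCCC[Sn](CCCC)(CCCC)C(=C)OCC; water, O
Why: Stille coupling of the aryl bromide with an acetyl-anion equivalent under neutral conditions, followed by very mild hydrolysis of the α-aryl enol ether 22, puts the acetyl group on C4a' with no regiochemical choice and leaves the MOM ether in place.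

Step 17
Reactants: 23 C4a'-acetyl compound
Product: 25 (2R,3S)-5,7-bis(benzyloxy)-2-Ar'-3-[5,7-bis(benzyloxy)-4-oxo-4H-chromen-8-yl]chroman-4-one, via enaminone 24 (not isolated)
Conditions: Me2NCH(OMe)2, toluene, 90 °C; concentrate; then 3 M HCl, MeOH–THF, 40 °C
Reagents that add atoms: N,N-dimethylformamide dimethyl acetal, COC(OC)N(C)C
Why: Enaminone chromone synthesis: condensation occurs at the only methyl group next to a carbonyl, and acid then removes the MOM group so that the freed phenol is captured at once by addition–elimination at the iminium carbon, before it can add to C4=O of unit B and dehydrate to a benzofuran; the first stage is kept short because C3–H can enolise in it.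

Step 18
Reactants: 25 chromone; 26 4-(benzyloxy)phenylboronic acid
Product: 27 (2R,3S)-5,7-bis(benzyloxy)-2-Ar'-3-{(2R)-5,7-bis(benzyloxy)-2-[4-(benzyloxy)phenyl]-4-oxochroman-8-yl}chroman-4-one
Conditions: Pd(OCOCF3)2 (10 mol %), (S)-4-tert-butyl-2-(pyridin-2-yl)-4,5-dihydrooxazole [(S)-t-BuPyOX, 12 mol %], NH4PF6, H2O, ClCH2CH2Cl, 60 °C
Reagents that add atoms: none
Why: Enantioselective conjugate addition of an arylboronic acid to a chromone by a cationic pyridine–oxazoline complex of divalent palladium: arylpalladation of C2'=C3' on the face left open by the tert-butyl group sets C2' as R, protonolysis of the palladium enolate frees the flavanone, and the base-free medium spares C2, C3 and the new centre.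

Step 19
Reactants: 27 heptabenzyl ether
Product: 28 (2R,3S)-2-(3,4-dihydroxyphenyl)-5,7-dihydroxy-3-[(2R)-5,7-dihydroxy-2-(4-hydroxyphenyl)-4-oxochroman-8-yl]chroman-4-one (CNP0105436.3)
Conditions: H2 (1 atm), Pd/C, EtOAc–MeOH, rt
Reagents that add atoms: none
Why: Hydrogenolysis of all seven benzyl ethers under neutral conditions, which leaves the two aryl ketones, the benzylic C–O ring bonds and the three stereocentres untouched.

Compound list
1 | 2,4,6-trihydroxybenzaldehyde | O=Cc1c(O)cc(O)cc1O | starting material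
2 | 2,4-bis(benzyloxy)-6-hydroxybenzaldehyde | O=Cc1c(O)cc(OCc2ccccc2)cc1OCc1ccccc1 | intermediate
3 | 4,6-bis(benzyloxy)-3-bromo-2-hydroxybenzaldehyde | O=Cc1c(O)c(Br)c(OCc2ccccc2)cc1OCc1ccccc1 | intermediate
4 | 4,6-bis(benzyloxy)-3-bromo-2-(methoxymethoxy)benzaldehyde | O=Cc1c(OCOC)c(Br)c(OCc2ccccc2)cc1OCc1ccccc1 | intermediate
5 | (±)-2-Ar-oxirane | C1OC1c1c(OCOC)c(Br)c(OCc2ccccc2)cc1OCc1ccccc1 | intermediate
6 | 2-Ar-acetaldehyde | O=CCc1c(OCOC)c(Br)c(OCc2ccccc2)cc1OCc1ccccc1 | intermediate
7 | (±)-1-Ar-but-3-yn-2-ol | C#CC(O)Cc1c(OCOC)c(Br)c(OCc2ccccc2)cc1OCc1ccccc1 | intermediate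
8 | 1-Ar-but-3-yn-2-one | C#CC(=O)Cc1c(OCOC)c(Br)c(OCc2ccccc2)cc1OCc1ccccc1 | intermediate
9 | (E)-1-Ar-4-methoxybut-3-en-2-one | CO/C=C/C(=O)Cc1c(OCOC)c(Br)c(OCc2ccccc2)cc1OCc1ccccc1 | intermediate
10 | (1E,3Z)-4-Ar-1-methoxy-3-(trimethylsilyloxy)buta-1,3-diene | CO/C=C/C(O[Si](C)(C)C)=C/c1c(OCOC)c(Br)c(OCc2ccccc2)cc1OCc1ccccc1 | intermediate
11 | 3,4-bis(benzyloxy)benzaldehyde | O=Cc1ccc(OCc2ccccc2)c(OCc2ccccc2)c1 | starting material
12 | (1E,5R)-4-Ar-5-Ar'-1-methoxy-5-(trimethylsilyloxy)pent-1-en-3-one (C4 epimers) | COCOc1c(Br)c(OCc2ccccc2)cc(OCc2ccccc2)c1C(C(=O)/C=C/OC)[C@@H](O[Si](C)(C)C)c1ccc(OCc2ccccc2)c(OCc2ccccc2)c1 | intermediate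
13 | (2R,3R)-2-Ar'-3-Ar-2,3-dihydro-4H-pyran-4-one (2,3-cis) | COCOc1c(Br)c(OCc2ccccc2)cc(OCc2ccccc2)c1[C@H]1C(=O)C=CO[C@H]1c1ccc(OCc2ccccc2)c(OCc2ccccc2)c1 | intermediate
14 | (2R,3S)-2-Ar'-3-Ar-2,3-dihydro-4H-pyran-4-one (2,3-trans) | COCOc1c(Br)c(OCc2ccccc2)cc(OCc2ccccc2)c1[C@@H]1C(=O)C=CO[C@H]1c1ccc(OCc2ccccc2)c(OCc2ccccc2)c1 | intermediate
15 | 2,2,6-trimethyl-4H-1,3-dioxin-4-one | CC1=CC(=O)OC(C)(C)O1 | starting material
16 | 2,2-dimethyl-6-methylidene-4-(trimethylsilyloxy)-6H-1,3-dioxine | C=C1C=C(O[Si](C)(C)C)OC(C)(C)O1 | intermediate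
17 | (2R,3S,6S)-2-Ar'-3-Ar-6-[(2,2-dimethyl-4-oxo-4H-1,3-dioxin-6-yl)methyl]-4-(trimethylsilyloxy)-3,6-dihydro-2H-pyran | COCOc1c(Br)c(OCc2ccccc2)cc(OCc2ccccc2)c1[C@@H]1C(O[Si](C)(C)C)=C[C@H](CC2=CC(=O)OC(C)(C)O2)O[C@H]1c1ccc(OCc2ccccc2)c(OCc2ccccc2)c1 | intermediate
18 | (2R,3S)-2-Ar'-3-Ar-6-[(2,2-dimethyl-4-oxo-4H-1,3-dioxin-6-yl)methyl]-2,3-dihydro-4H-pyran-4-one | COCOc1c(Br)c(OCc2ccccc2)cc(OCc2ccccc2)c1[C@@H]1C(=O)C=C(CC2=CC(=O)OC(C)(C)O2)O[C@H]1c1ccc(OCc2ccccc2)c(OCc2ccccc2)c1 | intermediate
19 | acylketene: 4-[(2R,3S)-2-Ar'-3-Ar-4-oxo-3,4-dihydro-2H-pyran-6-yl]-3-oxobut-1-en-1-one | COCOc1c(Br)c(OCc2ccccc2)cc(OCc2ccccc2)c1[C@@H]1C(=O)C=C(CC(=O)C=C=O)O[C@H]1c1ccc(OCc2ccccc2)c(OCc2ccccc2)c1 | intermediate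
20 | (2R,3S)-2-Ar'-3-Ar-5,7-dihydroxychroman-4-one | COCOc1c(Br)c(OCc2ccccc2)cc(OCc2ccccc2)c1[C@@H]1C(=O)c2c(O)cc(O)cc2O[C@H]1c1ccc(OCc2ccccc2)c(OCc2ccccc2)c1 | intermediate
21 | (2R,3S)-5,7-bis(benzyloxy)-2-Ar'-3-Ar-chroman-4-one | COCOc1c(Br)c(OCc2ccccc2)cc(OCc2ccccc2)c1[C@@H]1C(=O)c2c(OCc3ccccc3)cc(OCc3ccccc3)cc2O[C@H]1c1ccc(OCc2ccccc2)c(OCc2ccccc2)c1 | intermediate
22 | compound 21 with 1-ethoxyvinyl in place of Br | COCOc1c(C(=C)OCC)c(OCc2ccccc2)cc(OCc2ccccc2)c1[C@@H]1C(=O)c2c(OCc3ccccc3)cc(OCc3ccccc3)cc2O[C@H]1c1ccc(OCc2ccccc2)c(OCc2ccccc2)c1 | intermediate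
23 | compound 21 with acetyl in place of Br | COCOc1c(C(C)=O)c(OCc2ccccc2)cc(OCc2ccccc2)c1[C@@H]1C(=O)c2c(OCc3ccccc3)cc(OCc3ccccc3)cc2O[C@H]1c1ccc(OCc2ccccc2)c(OCc2ccccc2)c1 | intermediate
24 | compound 21 with (E)-3-(dimethylamino)acryloyl in place of Br | COCOc1c(C(=O)/C=C/N(C)C)c(OCc2ccccc2)cc(OCc2ccccc2)c1[C@@H]1C(=O)c2c(OCc3ccccc3)cc(OCc3ccccc3)cc2O[C@H]1c1ccc(OCc2ccccc2)c(OCc2ccccc2)c1 | intermediate
25 | (2R,3S)-5,7-bis(benzyloxy)-2-Ar'-3-[5,7-bis(benzyloxy)-4-oxo-4H-chromen-8-yl]chroman-4-one | O=c1ccoc2c1c(OCc1ccccc1)cc(OCc1ccccc1)c2[C@@H]1C(=O)c2c(OCc3ccccc3)cc(OCc3ccccc3)cc2O[C@H]1c1ccc(OCc2ccccc2)c(OCc2ccccc2)c1 | intermediate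
26 | 4-(benzyloxy)phenylboronic acid | OB(O)c1ccc(OCc2ccccc2)cc1 | starting material
27 | heptabenzyl ether of the target, (2R,3S,2'R) | O=C1C[C@H](c2ccc(OCc3ccccc3)cc2)Oc2c1c(OCc1ccccc1)cc(OCc1ccccc1)c2[C@@H]1C(=O)c2c(OCc3ccccc3)cc(OCc3ccccc3)cc2O[C@H]1c1ccc(OCc2ccccc2)c(OCc2ccccc2)c1 | intermediate
28 | (2R,3S)-2-(3,4-dihydroxyphenyl)-5,7-dihydroxy-3-[(2R)-5,7-dihydroxy-2-(4-hydroxyphenyl)-4-oxochroman-8-yl]chroman-4-one | O=C1C[C@H](c2ccc(O)cc2)Oc2c1c(O)cc(O)c2[C@@H]1C(=O)c2c(O)cc(O)cc2O[C@H]1c1ccc(O)c(O)c1 | target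

Total step count: 19. Longest linear sequence: 18 (steps 1–10 and 12–19; step 11 prepares the side reagent 16).

Steps most likely to fail

Step 14. The acylketene may be consumed between molecules (dimerisation, or capture by traces of water followed by decarboxylation) faster than C5 reaches C4a. The fallback uses known chemistry and sets out from 18. The same thermolysis is run in toluene containing methanol, which traps the ketene as the methyl β-keto ester F1. One equivalent of KOt-Bu in THF then deprotonates C8. The resulting dienolate is acylated at C4a by the ester in a Claisen (Dieckmann-type) condensation, as used for polyketide-type triketo esters. The closed oxygen ring again excludes the aldol mode. Acidification returns the route at 20.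

Step 10. The aryl-flanked diene terminus may approach the bound aldehyde too slowly. Desilylation of the diene, an uncatalysed background reaction or poor facial discrimination could then take over. The base treatment may also erode enantiomeric purity by reversible opening of C2–O1. The fallback sets out from 9 and 11 and makes the two bonds one at a time. Enone 9 is enolised with diisopinocampheylboron triflate (the antipode chosen for Re-face attack) and i-Pr2NEt, and the (Z)-boron enolate adds to 11 through a closed six-membered transition state to give the syn-aldol F2. CF3CO2H cyclises F2 with loss of methanol. The route is rejoined at 13, which is equilibrated to 14 as before.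

Step 18. The chromone, flanked by the 5'-benzyloxy group and the bulky C8' substituent, may bind the catalyst poorly, so that protodeboronation outruns arylation. The stereocentres of unit B may also oppose the ligand (mismatched facial selection). The fallback sets out from 25 and gives up catalyst control. Stoichiometric (4-BnOC6H4)2CuLi with Me3SiCl in THF at −78 °C adds to C2' and gives the silyl enol ether F3 as both C2' epimers. Mild acidic work-up gives 27 together with its (2'S) epimer F4. These are diastereomers and are separated by chromatography, and the route is rejoined at 27.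

Further compounds
F1 | step 14 | methyl 4-[(2R,3S)-2-Ar'-3-Ar-4-oxo-3,4-dihydro-2H-pyran-6-yl]-3-oxobutanoate | COCOc1c(Br)c(OCc2ccccc2)cc(OCc2ccccc2)c1[C@@H]1C(=O)C=C(CC(=O)CC(=O)OC)O[C@H]1c1ccc(OCc2ccccc2)c(OCc2ccccc2)c1
F2 | step 10 | (1E,4R,5R)-4-Ar-5-Ar'-5-hydroxy-1-methoxypent-1-en-3-one (syn-aldol) | COCOc1c(Br)c(OCc2ccccc2)cc(OCc2ccccc2)c1[C@@H](C(=O)/C=C/OC)[C@@H](O)c1ccc(OCc2ccccc2)c(OCc2ccccc2)c1
F3 | step 18 | 4'-(trimethylsilyloxy)-2'H-chromene from aryl addition to 25 (C2' epimers) | C[Si](C)(C)OC1=CC(c2ccc(OCc3ccccc3)cc2)Oc2c1c(OCc1ccccc1)cc(OCc1ccccc1)c2[C@@H]1C(=O)c2c(OCc3ccccc3)cc(OCc3ccccc3)cc2O[C@H]1c1ccc(OCc2ccccc2)c(OCc2ccccc2)c1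
F4 | step 18 | (2'S) epimer of 27 | O=C1C[C@@H](c2ccc(OCc3ccccc3)cc2)Oc2c1c(OCc1ccccc1)cc(OCc1ccccc1)c2[C@@H]1C(=O)c2c(OCc3ccccc3)cc(OCc3ccccc3)cc2O[C@H]1c1ccc(OCc2ccccc2)c(OCc2ccccc2)c1
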